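## Retrosynthetic overview

1. Target 16 ⇒ triol 12 + 2 × 4-hydroxybenzoic acid 13 (both ester C–O bonds, made last).
2. 12 ⇒ aryl bromide 6: the C5 side chain comes from a Heck reaction and DIBAL reduction, and the C3–CH2OH from trimming a glycerol-derived dioxolane by glycol cleavage and reduction.
3. 6 ⇒ alkenylphenol 3 + 4-bromoguaiacol 4 by an anodic dehydrogenative [3+2] coupling: C3–C3a forms first, then O1–C2 (the dihydrofuran, the only ring built). Both ring stereocentres are relayed from the dioxolane carbon.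
4. 3 ⇒ 4-bromo-2,6-dimethoxyphenol 1 + (S)-vinyl dioxolane 2 by a Heck reaction; both benzene rings are bought.

Assumption: (4S)-2,2-dimethyl-4-vinyl-1,3-dioxolane 2, the vinyl acetonide that corresponds to D-mannitol-derived (R)-glyceraldehyde acetonide, is taken as a catalogue chiral-pool compound.

## Route

Step 1
Reactants: 1 4-bromo-2,6-dimethoxyphenol; 2 (4S)-2,2-dimethyl-4-vinyl-1,3-dioxolane (1.5 equiv)
Product: 3 4-[(E)-2-[(4S)-2,2-dimethyl-1,3-dioxolan-4-yl]ethenyl]-2,6-dimethoxyphenol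
Conditions: Herrmann–Beller palladacycle (1 mol%), NaOAc (1.5 equiv), DMA, 120 °C, sealed tube
Reagents that add atoms: none
Why: Mizoroki–Heck reaction in which aryl-Pd adds to the terminal vinyl carbon and syn β-H elimination toward the benzylic side gives the conjugated (E)-styrene, while the bought dioxolane stereocentre is not touched.

Step 2
Reactants: 3 alkenylphenol (added over 6 h); 4 4-bromo-2-methoxyphenol (5 equiv, excess recovered)
Product: 6 4-[(2S,3S)-5-bromo-3-[(4S)-2,2-dimethyl-1,3-dioxolan-4-yl]-7-methoxy-2,3-dihydro-1-benzofuran-2-yl]-2,6-dimethoxyphenol (2,3-trans), via quinone methide 5 (not isolated)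
Conditions: undivided cell, BDD anode / Pt cathode, HFIP, Bu4NBF4 (0.1 M), 2,6-lutidine (1 equiv), 2.5 mA cm−2, 2.2 F mol−1 based on 3, 10 °C
Reagents that add atoms: none
Why: Proposed new method: the anode oxidises only the conjugated syringyl phenol 3 (lowest potential, lutidine-assisted PCET) by two electrons to a vinylogous phenoxonium ion that is electrophilic at the alkene carbon next to the dioxolane; in HFIP, which stabilises the cation and disfavours O-attack, the carbon ortho to OH of excess 4 attacks this carbon anti to the dioxolane C–O bond (Felkin–Anh / inside-alkoxy 1,2-induction from the (S)-centre, expected about 4–8:1, diastereomers separable because the dioxolane stereocentre is still present) to give quinone methide 5, whose intramolecular oxa-1,6-addition closes the dihydrofuran with the thermodynamically preferred 2,3-trans geometry; the closest known reaction types are the anodic β-5 dehydrodimerisation of 4-propenylphenols, anodic phenol–arene cross-coupling on BDD in HFIP and oxidative phenol–alkene [3+2] annulation, and what is new is the cross-selective version with the alkenylphenol as the only oxidised partner combined with acyclic stereoinduction from a chiral-pool allylic centre.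

Step 3
Reactants: 6 bromo-dihydrobenzofuran phenol
Product: 7 4-[(2S,3S)-5-bromo-3-[(4S)-2,2-dimethyl-1,3-dioxolan-4-yl]-7-methoxy-2,3-dihydro-1-benzofuran-2-yl]-2,6-dimethoxyphenyl acetate
Conditions: Ac2O (1.5 equiv), pyridine, DMAP (cat.), CH2Cl2, 0 °C to rt
Reagents that add atoms: acetic anhydride, CC(=O)OC(C)=O
Why: DMAP-catalysed acetylation of the only OH protects the electron-rich phenol from periodate in step 5 and stops the benzylic C2–O bond from ionising through a quinone methide; no stereocentre is involved.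

Step 4
Reactants: 7 aryl bromide; 8 methyl acrylate (3 equiv)
Product: 9 methyl (E)-3-[(2S,3S)-2-(4-acetoxy-3,5-dimethoxyphenyl)-3-[(4S)-2,2-dimethyl-1,3-dioxolan-4-yl]-7-methoxy-2,3-dihydro-1-benzofuran-5-yl]prop-2-enoate
Conditions: Herrmann–Beller palladacycle (2 mol%), NaOAc (1.5 equiv), DMA, 120 °C, sealed tube
Reagents that add atoms: none
Why: Mizoroki–Heck reaction of an electron-rich aryl bromide with an acrylate gives only the (E)-cinnamate, and the aryl acetate, acetonide and both ring stereocentres are inert to NaOAc/Pd.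

Step 5
Reactants: 9 acetonide
Product: 11 methyl (E)-3-[(2S,3S)-2-(4-acetoxy-3,5-dimethoxyphenyl)-3-formyl-7-methoxy-2,3-dihydro-1-benzofuran-5-yl]prop-2-enoate, via diol 10 (not isolated)
Conditions: H5IO6 (1.5 equiv), EtOAc, 0 °C to rt, 2 h; cold NaHCO3 wash, crude used at once
Reagents that add atoms: none
Why: Periodic acid hydrolyses the terminal acetonide and then carries out Malaprade glycol cleavage in the same flask, so the dioxolane CH carbon becomes the C3 formyl carbon and its stereocentre is erased after it has done its work, while C2 and C3 are untouched under cold, acidic, base-free conditions.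

Step 6
Reactants: 11 aldehyde ester acetate
Product: 12 4-[(2S,3R)-3-(hydroxymethyl)-5-[(E)-3-hydroxyprop-1-enyl]-7-methoxy-2,3-dihydro-1-benzofuran-2-yl]-2,6-dimethoxyphenol
Conditions: DIBAL-H (8 equiv), CH2Cl2/toluene, −78 to −40 °C; aq. Rochelle salt
Reagents that add atoms: none
Why: DIBAL-H global reduction turns the aldehyde into CH2OH, the enoate into the (E)-allylic alcohol by 1,2-reduction and cleaves the aryl acetate, and the cold, non-basic hydride does not epimerise C3.

Step 7
Reactants: 12 triol; 13 4-hydroxybenzoic acid (2.4 equiv)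
Product: 16 quiquesetinerviusin B, [(2S,3R)-2-(4-hydroxy-3,5-dimethoxyphenyl)-5-[(E)-3-(4-hydroxybenzoyloxy)prop-1-enyl]-7-methoxy-2,3-dihydro-1-benzofuran-3-yl]methyl 4-hydroxybenzoate, via allylic mono-ester 14 (not isolated), via ring-CH2 mono-ester 15 (not isolated)
Conditions: PPh3 (2.5 equiv), DIAD (2.5 equiv, slow addition), THF, 0 °C to rt
Reagents that add atoms: none
Why: Mitsunobu esterification in which the carboxylic acid (pKa about 4.5) is the only pronucleophile acidic enough to react quickly, so both primary alkoxyphosphonium ions are displaced by carboxylate while the phenols stay free, and no stereocentre sits at a reacting carbon.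

## Compound list

1 | 4-bromo-2,6-dimethoxyphenol | COc1cc(Br)cc(OC)c1O | starting material
2 | (4S)-2,2-dimethyl-4-vinyl-1,3-dioxolane | C=C[C@H]1COC(C)(C)O1 | starting material
3 | 4-[(E)-2-[(4S)-2,2-dimethyl-1,3-dioxolan-4-yl]ethenyl]-2,6-dimethoxyphenol | COc1cc(/C=C/[C@H]2COC(C)(C)O2)cc(OC)c1O | intermediate
4 | 4-bromo-2-methoxyphenol | COc1cc(Br)ccc1O | starting material
5 | 4-[(2R)-2-(5-bromo-2-hydroxy-3-methoxyphenyl)-2-[(4S)-2,2-dimethyl-1,3-dioxolan-4-yl]ethylidene]-2,6-dimethoxycyclohexa-2,5-dien-1-one (quinone methide) | COC1=CC(=C[C@H](c2cc(Br)cc(OC)c2O)[C@H]2COC(C)(C)O2)C=C(OC)C1=O | intermediate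
6 | 4-[(2S,3S)-5-bromo-3-[(4S)-2,2-dimethyl-1,3-dioxolan-4-yl]-7-methoxy-2,3-dihydro-1-benzofuran-2-yl]-2,6-dimethoxyphenol (2,3-trans) | COc1cc([C@H]2Oc3c(OC)cc(Br)cc3[C@@H]2[C@H]4COC(C)(C)O4)cc(OC)c1O | intermediate
7 | 4-[(2S,3S)-5-bromo-3-[(4S)-2,2-dimethyl-1,3-dioxolan-4-yl]-7-methoxy-2,3-dihydro-1-benzofuran-2-yl]-2,6-dimethoxyphenyl acetate | COc1cc([C@H]2Oc3c(OC)cc(Br)cc3[C@@H]2[C@H]4COC(C)(C)O4)cc(OC)c1OC(C)=O | intermediate
8 | methyl acrylate | C=CC(=O)OC | starting material
9 | methyl (E)-3-[(2S,3S)-2-(4-acetoxy-3,5-dimethoxyphenyl)-3-[(4S)-2,2-dimethyl-1,3-dioxolan-4-yl]-7-methoxy-2,3-dihydro-1-benzofuran-5-yl]prop-2-enoate | COc1cc([C@H]2Oc3c(OC)cc(/C=C/C(=O)OC)cc3[C@@H]2[C@H]4COC(C)(C)O4)cc(OC)c1OC(C)=O | intermediate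
10 | methyl (E)-3-[(2S,3R)-2-(4-acetoxy-3,5-dimethoxyphenyl)-3-[(1S)-1,2-dihydroxyethyl]-7-methoxy-2,3-dihydro-1-benzofuran-5-yl]prop-2-enoate | COc1cc([C@H]2Oc3c(OC)cc(/C=C/C(=O)OC)cc3[C@@H]2[C@H](O)CO)cc(OC)c1OC(C)=O | intermediate
11 | methyl (E)-3-[(2S,3S)-2-(4-acetoxy-3,5-dimethoxyphenyl)-3-formyl-7-methoxy-2,3-dihydro-1-benzofuran-5-yl]prop-2-enoate | COc1cc([C@H]2Oc3c(OC)cc(/C=C/C(=O)OC)cc3[C@@H]2C=O)cc(OC)c1OC(C)=O | intermediate
12 | 4-[(2S,3R)-3-(hydroxymethyl)-5-[(E)-3-hydroxyprop-1-enyl]-7-methoxy-2,3-dihydro-1-benzofuran-2-yl]-2,6-dimethoxyphenol | COc1cc([C@H]2Oc3c(OC)cc(/C=C/CO)cc3[C@@H]2CO)cc(OC)c1O | intermediate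
13 | 4-hydroxybenzoic acid | OC(=O)c1ccc(O)cc1 | starting material
14 | (E)-3-[(2S,3R)-2-(4-hydroxy-3,5-dimethoxyphenyl)-3-(hydroxymethyl)-7-methoxy-2,3-dihydro-1-benzofuran-5-yl]prop-2-enyl 4-hydroxybenzoate | COc1cc([C@H]2Oc3c(OC)cc(/C=C/COC(=O)c4ccc(O)cc4)cc3[C@@H]2CO)cc(OC)c1O | intermediate
15 | [(2S,3R)-2-(4-hydroxy-3,5-dimethoxyphenyl)-5-[(E)-3-hydroxyprop-1-enyl]-7-methoxy-2,3-dihydro-1-benzofuran-3-yl]methyl 4-hydroxybenzoate | COc1cc([C@H]2Oc3c(OC)cc(/C=C/CO)cc3[C@@H]2COC(=O)c2ccc(O)cc2)cc(OC)c1O | intermediate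
16 | quiquesetinerviusin B, (2S,3R) | COc1cc([C@H]2Oc3c(OC)cc(/C=C/COC(=O)c4ccc(O)cc4)cc3[C@@H]2COC(=O)c2ccc(O)cc2)cc(OC)c1O | target

## Summary

Total step count: 7. Longest linear sequence: 7 steps (1 → 3 → 6 → 7 → 9 → 11 → 12 → 16).

The three steps most likely to fail:

**Step 2 (the proposed new anodic [3+2] coupling).** The risks are 8–8 homodimerisation of 3, O-alkylation of 4 instead of C-alkylation, and a low or reversed facial preference. If only the sense of induction is wrong, the enantiomer of 2 is used instead. The fallback uses known chemistry and sets out from 3 and 4. Phenol 4 is iodinated ortho to OH (NIS, MeCN, 0 °C) to give 4-bromo-2-iodo-6-methoxyphenol F1. F1 and 3 are then joined by a Pd-catalysed Heck-type oxyarylation (Pd(OAc)2, PPh3, K2CO3, acetone/DMF, 70 °C, silver-free so that 3 is not oxidised). Oxidative addition occurs at C–I only, the aryl group is delivered to the alkene carbon next to the dioxolane, and the benzylic C–Pd bond is displaced by the ortho-phenol oxygen through the same quinone methide to give the trans ring. This returns to the route at 6.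

**Step 5 (one-pot acetonide and glycol cleavage to the α-aryl aldehyde).** The risks are acid damage and, above all, enolisation of 11 with β-elimination of the ring oxygen, which would erode both stereocentres. The fallback sets out from 7 and excises the carbon before the acrylate is present, reducing the aldehyde in the flask where it forms. Aqueous 80% AcOH at 40 °C gives 4-[(2S,3R)-5-bromo-3-[(1S)-1,2-dihydroxyethyl]-7-methoxy-2,3-dihydro-1-benzofuran-2-yl]-2,6-dimethoxyphenyl acetate F2. NaIO4 in THF/pH 7 buffer at 0 °C cleaves it to 4-[(2S,3S)-5-bromo-3-formyl-7-methoxy-2,3-dihydro-1-benzofuran-2-yl]-2,6-dimethoxyphenyl acetate F3, which is never isolated because NaBH4 is added to the same flask. This gives 4-[(2S,3R)-5-bromo-3-(hydroxymethyl)-7-methoxy-2,3-dihydro-1-benzofuran-2-yl]-2,6-dimethoxyphenyl acetate F4. A Heck reaction with 8 under the step 4 conditions gives methyl (E)-3-[(2S,3R)-2-(4-acetoxy-3,5-dimethoxyphenyl)-3-(hydroxymethyl)-7-methoxy-2,3-dihydro-1-benzofuran-5-yl]prop-2-enoate F5. DIBAL-H then reduces the ester and removes the acetate, returning to the route at 12.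

**Step 7 (protecting-group-free double Mitsunobu).** The risks are phenol O-alkylation, SN2′ or ionisation at the electron-rich cinnamyl position, and incomplete second esterification. The fallback sets out from 12 and uses acylation followed by selective aminolysis. Exhaustive acylation with 4-acetoxybenzoyl chloride (3.5 equiv, pyridine, DMAP, CH2Cl2, 0 °C) gives [(2S,3R)-2-[4-(4-acetoxybenzoyloxy)-3,5-dimethoxyphenyl]-5-[(E)-3-(4-acetoxybenzoyloxy)prop-1-enyl]-7-methoxy-2,3-dihydro-1-benzofuran-3-yl]methyl 4-acetoxybenzoate F6. Pyrrolidine (THF, 0 °C to rt) then cleaves the three aryl acetates and the aryl benzoate on the syringyl oxygen, all phenolic esters, far faster than the two alkyl benzoates. This returns to the route at 16.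

## Further compounds

F1 | step 2 | 4-bromo-2-iodo-6-methoxyphenol | COc1cc(Br)cc(I)c1O
F2 | step 5 | 4-[(2S,3R)-5-bromo-3-[(1S)-1,2-dihydroxyethyl]-7-methoxy-2,3-dihydro-1-benzofuran-2-yl]-2,6-dimethoxyphenyl acetate | COc1cc([C@H]2Oc3c(OC)cc(Br)cc3[C@@H]2[C@H](O)CO)cc(OC)c1OC(C)=O
F3 | step 5 | 4-[(2S,3S)-5-bromo-3-formyl-7-methoxy-2,3-dihydro-1-benzofuran-2-yl]-2,6-dimethoxyphenyl acetate | COc1cc([C@H]2Oc3c(OC)cc(Br)cc3[C@@H]2C=O)cc(OC)c1OC(C)=O
F4 | step 5 | 4-[(2S,3R)-5-bromo-3-(hydroxymethyl)-7-methoxy-2,3-dihydro-1-benzofuran-2-yl]-2,6-dimethoxyphenyl acetate | COc1cc([C@H]2Oc3c(OC)cc(Br)cc3[C@@H]2CO)cc(OC)c1OC(C)=O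
F5 | step 5 | methyl (E)-3-[(2S,3R)-2-(4-acetoxy-3,5-dimethoxyphenyl)-3-(hydroxymethyl)-7-methoxy-2,3-dihydro-1-benzofuran-5-yl]prop-2-enoate | COc1cc([C@H]2Oc3c(OC)cc(/C=C/C(=O)OC)cc3[C@@H]2CO)cc(OC)c1OC(C)=O
F6 | step 7 | [(2S,3R)-2-[4-(4-acetoxybenzoyloxy)-3,5-dimethoxyphenyl]-5-[(E)-3-(4-acetoxybenzoyloxy)prop-1-enyl]-7-methoxy-2,3-dihydro-1-benzofuran-3-yl]methyl 4-acetoxybenzoate | COc1cc([C@H]2Oc3c(OC)cc(/C=C/COC(=O)c4ccc(OC(C)=O)cc4)cc3[C@@H]2COC(=O)c2ccc(OC(C)=O)cc2)cc(OC)c1OC(=O)c1ccc(OC(C)=O)cc1
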